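**Retrosynthetic overview**
1. Target 14 is cut into two molecules of N-methylflindersine 11. The central dihydropyran is opened at the bond from the unit A oxygen to pyran C4 of unit B and at the bond from the isobutenyl methine to pyran C3 of unit B. Forward, this is a chiral-acid-controlled oxa-[4+2] of acid-opened 11 (allyl cation 12) with the pyran alkene of a second 11, and all three stereocentres form there.
2. 11 is cut at the aryl ether bond O–C4 and at the C3–CH bond of the quinolone. Forward, the C=O of prenal 7 adds across the C3≡C4 bond of quinolonyne 8, followed by 4π opening and oxa-6π closure.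
3. Enabling feature: in each 2-quinolone half the ether oxygen sits on C4 and a carbon on the adjacent C3, beside the C2 lactam carbonyl. This O–C4=C3–C array is the footprint of a carbonyl group added across a C3≡C4 aryne, and the C2 carbonyl polarises that aryne so that oxygen goes to C4.
4. Ring order: benzo-fused pyridone bought as 1, then the pyran of 11 (step 3), then the central dihydropyran (step 4).
5. Aryne precursor 6 comes from 1 by C3 bromination and O-to-C silyl migration/triflation.

Key step: step 3

Assumption: the sense of induction of the chiral acid in step 4 cannot be derived from precedent; the (R)-acid is written, and its (S)-antipode is used if a first run shows the opposite sense.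

**Step 1**
Reactants: 1 4-hydroxy-1-methylquinolin-2(1H)-one
Product: 2 3-bromo-4-hydroxy-1-methylquinolin-2(1H)-one
Conditions: NBS (1.0 equiv), MeCN, 0 °C to rt
Reagents that add atoms: N-bromosuccinimide, O=C1CCC(=O)N1Br
Why: Electrophilic bromination of a vinylogous acid, in which the enolic C3 is the only nucleophilic carbon, so one equivalent of NBS should give the 3-bromide; no stereocentre is formed.

**Step 2**
Reactants: 2 3-bromo-4-hydroxy-1-methylquinolin-2(1H)-one
Product: 6 1-methyl-2-oxo-3-(trimethylsilyl)-1,2-dihydroquinolin-4-yl trifluoromethanesulfonate, via O-silyl ether 3 (not isolated), via 3-lithio silyl ether 4 (not isolated), via lithium 4-olate 5 (not isolated)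
Conditions: HMDS, THF, 65 °C, then evaporation; n-BuLi, THF, −100 to −78 °C; Tf2O, −100 to −78 °C
Reagents that add atoms: hexamethyldisilazane, C[Si](C)(C)N[Si](C)(C)C; trifluoromethanesulfonic anhydride, O=S(=O)(OS(=O)(=O)C(F)(F)F)C(F)(F)F
Why: Standard 2-silylaryl triflate synthesis by O-silylation, Br–Li exchange (faster than addition to the lactam at −100 °C), retro-Brook 1,3-O-to-C silyl shift driven by formation of the stabilised 4-olate, and O-triflation at O4 with C3 blocked; no stereocentre is formed.

**Step 3**
Reactants: 6 1-methyl-2-oxo-3-(trimethylsilyl)-1,2-dihydroquinolin-4-yl trifluoromethanesulfonate; 7 3-methylbut-2-enal (prenal)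
Product: 11 N-methylflindersine (2,2,6-trimethyl-2H-pyrano[3,2-c]quinolin-5(6H)-one), via quinolonyne 8 (not isolated), via oxete 9 (not isolated), via o-quinone methide 10 (not isolated)
Conditions: CsF (3 equiv), 7 (4 equiv), MeCN, rt to 50 °C
Reagents that add atoms: none
Why: Proposed new method: fluoride should remove the C3 silyl group and expel the C4 triflate to give the strained 3,4-quinolonyne 8, whose C4 takes the nucleophilic carbonyl oxygen of prenal while negative charge builds at C3 beside the C2 carbonyl, and C3 then bonds to the former aldehyde carbon to give oxete 9 (net [2+2] of C=O across the aryne). Thermal 4π opening of 9 cleaves its O–CH bond and gives o-quinone methide 10. The closest known reaction type is the fluoride-induced union of benzyne (from 2-(trimethylsilyl)phenyl triflate) with α,β-unsaturated aldehydes to give 2H-chromenes, together with the generation of 3,4-pyridynes and strained cyclohexynes from silyl triflates; the new element is the lactam-conjugated heteroaryne. The pyran ring, the only ring kept, closes by thermal disrotatory oxa-6π electrocyclisation of the 1-oxatriene O=C4–C3=CH–CH=CMe2 (bond O–CMe2), the transient oxete having closed by carbanion attack on the oxocarbenium carbon. No stereocentre survives, since the oxete methine is lost on ring opening and 11 is achiral. The step needs O-attack at C4 and not C3 (secured by the C2 carbonyl, as in 3,4-pyridynes with an inductively withdrawing C2 substituent), [2+2] and not ene or direct [4+2] (secured by the nucleophilic oxygen of the s-trans enal), and closure through the C4 oxygen and not the lactam oxygen (secured by regaining the 2-quinolone sextet from the E isomer of 10).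

**Step 4**
Reactants: 11 N-methylflindersine (two molecules)
Product: 14 target dimer (S at the isobutenyl methine; R at the O-bearing methine; S at the ring-fusion methine), via allyl cation 12 (not isolated), via benzylic cation 13 (not isolated)
Conditions: (R)-3,3′-bis(2,4,6-triisopropylphenyl)-1,1′-binaphthyl-2,2′-diyl N-(trifluoromethylsulfonyl)phosphoramide (10 mol%), toluene, 5 Å molecular sieves, 0 °C to rt
Reagents that add atoms: none
Why: Proposed new method: the strong chiral acid should protonate one molecule of 11 at the pyran oxygen and ionise its O–CMe2 bond to allyl cation 12 (the O-protonated form of the o-quinone methide, ion-paired with the chiral phosphoramide anion, and not the neutral quinone methide), the nucleophilic pyran C3 of a second 11 should add to the cationic methine of 12 to give benzylic cation 13, and the free C4 hydroxyl of unit A should close onto the oxygen-stabilised pyran C4 cation of unit B with return of the proton to the catalyst, a stepwise inverse-demand oxa-[4+2] whose closest known relatives are the achiral Brønsted-acid dimerisation of 2,2-dimethyl-2H-chromenes and chiral phosphoric acid catalysed [4+2] reactions of ortho-quinone methides with styrene-type alkenes; the cis ring fusion follows from closure on the face of the ring-bound cis alkene that took the first bond, the isobutenyl group should end anti to the CMe2 carbon by exo approach of the bulky alkene partner, and the absolute configuration (S, R, S) rests on the chiral counter-anion that accompanies 12 in the C–C bond-forming event.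

**Compound list**
1 | 4-hydroxy-1-methylquinolin-2(1H)-one | Cn1c(=O)cc(O)c2ccccc21 | starting material
2 | 3-bromo-4-hydroxy-1-methylquinolin-2(1H)-one | Cn1c(=O)c(Br)c(O)c2ccccc21 | intermediate
3 | 3-bromo-1-methyl-4-(trimethylsilyloxy)quinolin-2(1H)-one | Cn1c(=O)c(Br)c(O[Si](C)(C)C)c2ccccc21 | intermediate
4 | 3-lithio-1-methyl-4-(trimethylsilyloxy)quinolin-2(1H)-one | Cn1c(=O)c([Li])c(O[Si](C)(C)C)c2ccccc21 | intermediate
5 | lithium 1-methyl-2-oxo-3-(trimethylsilyl)-1,2-dihydroquinolin-4-olate | Cn1c(=O)c([Si](C)(C)C)c([O-])c2ccccc21.[Li+] | intermediate
6 | 1-methyl-2-oxo-3-(trimethylsilyl)-1,2-dihydroquinolin-4-yl trifluoromethanesulfonate | Cn1c(=O)c([Si](C)(C)C)c(OS(=O)(=O)C(F)(F)F)c2ccccc21 | intermediate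
7 | 3-methylbut-2-enal (prenal) | CC(C)=CC=O | starting material
8 | 1-methyl-3,4-didehydroquinolin-2(1H)-one (3,4-quinolonyne) | CN1C(=O)C#Cc2ccccc21 | intermediate
9 | oxete: 2H-oxete fused through its C=C bond to C3–C4 of 1-methylquinolin-2-one, oxygen on C4, 2-methylprop-1-enyl group on the sp3 carbon; racemic | CC(C)=CC1OC2=C1C(=O)N(C)c1ccccc12 | intermediate
10 | (3E)-1-methyl-3-(3-methylbut-2-en-1-ylidene)quinoline-2,4(1H,3H)-dione (o-quinone methide, isobutenyl on the side of the C4 carbonyl) | CC(C)=C/C=C1\C(=O)c2ccccc2N(C)C1=O | intermediate
11 | N-methylflindersine, 2,2,6-trimethyl-2H-pyrano[3,2-c]quinolin-5(6H)-one | CC1(C)C=Cc2c(O1)c1ccccc1n(C)c2=O | intermediate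
12 | allyl cation: (4-hydroxy-1-methyl-2-oxo-1,2-dihydroquinolin-3-yl)(2-methylprop-1-en-1-yl)methylium, the O-protonated form of 10; counter-ion is the phosphoramide anion of the catalyst | CC(C)=C[CH+]c1c(O)c2ccccc2n(C)c1=O | intermediate
13 | benzylic cation: 2,2,6-trimethyl-5-oxo-3,4,5,6-tetrahydro-2H-pyrano[3,2-c]quinolin-4-ylium carrying at pyran C3 a 1-(4-hydroxy-1-methyl-2-oxo-1,2-dihydroquinolin-3-yl)-3-methylbut-2-en-1-yl group; (S) at the side-chain methine and (R) at pyran C3, the same arrangement in space as in 14; counter-ion is the phosphoramide anion of the catalyst | CC(C)=C[C@H](c1c(O)c2ccccc2n(C)c1=O)[C@H]1[CH+]c2c(c3ccccc3n(C)c2=O)OC1(C)C | intermediate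
14 | target: unit B is a (3S,4R)-3,4-dihydro-2,2,6-trimethylpyrano[3,2-c]quinolin-5-one; its C4 carries the 4-oxygen and its C3 carries, through an (S)-CH(CH=CMe2) methine, the 3-carbon of a second 1-methylquinolin-2-one (unit A); central dihydropyran cis-fused, isobutenyl trans to the CMe2 carbon | CC(C)=C[C@@H]1c2c(c3ccccc3n(C)c2=O)O[C@H]2c3c(c4ccccc4n(C)c3=O)OC(C)(C)[C@@H]12 | target

**Step count and risks**
Total step count: 4. Longest linear sequence: 4 (steps 1 to 4; compound 11 enters step 4 twice).

Steps most likely to fail:

Step 3 (proposed method). The heteroaryne may be consumed unproductively: oxygen attack at C3 instead of C4, ene reaction with the methyl groups of prenal, fluoride addition or oligomerisation. The precursor may also lose its silyl group by protodesilylation before the triflate departs, and the ring-opened intermediate may close through the lactam oxygen. Fallback by known chemistry: setting out from compounds 1 and 7, a Knoevenagel condensation at C3 of 1 (pyridine, 110 °C) forms o-quinone methide 10 in the flask, which closes by oxa-6π electrocyclisation. The route is rejoined at compound 11. This fallback makes no compound outside the list (F0).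

Step 4 (proposed method). Turnover may stall because the basic lactam carbonyls of substrate and product bind the acid. Other dimerisation modes may compete, for example proton loss from the allyl cation to a diene followed by carbo-Diels–Alder reaction. Facial selectivity may be poor, and reversible ionisation of the doubly activated C–O bond of the product may erode it. Fallback by known chemistry: setting out from compound 11, an achiral acid (CF3CO2H, CH2Cl2, rt) promotes the same dimerisation through cation 12 without control of absolute sense. This should give 14 together with its mirror image, the (R,S,R)-enantiomer of 14 F1, the latter by way of the mirror image of the benzylic cation, the enantiomer of 13 F2. The two dimers are separated by preparative HPLC on an amylose tris(3,5-dimethylphenylcarbamate) stationary phase, and the route comes back at compound 14.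

Step 2. n-BuLi may add to the lactam carbonyl, the C3-lithio species 4 may expel silanolate instead of undergoing silyl migration, or triflation may go to the lactam oxygen. Fallback: setting out from compound 2, t-BuLi (3 equiv, THF, −78 °C) first deprotonates the hydroxyl to lithium 3-bromo-1-methyl-2-oxo-1,2-dihydroquinolin-4-olate F3. It then exchanges bromine for lithium to give lithium 3-lithio-1-methyl-2-oxo-1,2-dihydroquinolin-4-olate F4, in which no leaving group sits beside the carbanion. Me3SiCl (2.2 equiv) silylates carbon and oxygen to 1-methyl-3-(trimethylsilyl)-4-(trimethylsilyloxy)quinolin-2(1H)-one F5. MeLi (THF, 0 °C) then cleaves only the labile O–Si bond, and the route comes back at compound 5, which is triflated as in step 2.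

**Further compounds**
F0 | step 3 | none | none
F1 | step 4 | (R,S,R)-enantiomer of 14 | CC(C)=C[C@H]1c2c(c3ccccc3n(C)c2=O)O[C@@H]2c3c(c4ccccc4n(C)c3=O)OC(C)(C)[C@H]12
F2 | step 4 | enantiomer of 13, (R) at the side-chain methine and (S) at pyran C3 | CC(C)=C[C@@H](c1c(O)c2ccccc2n(C)c1=O)[C@@H]1[CH+]c2c(c3ccccc3n(C)c2=O)OC1(C)C
F3 | step 2 | lithium 3-bromo-1-methyl-2-oxo-1,2-dihydroquinolin-4-olate | Cn1c(=O)c(Br)c([O-])c2ccccc21.[Li+]
F4 | step 2 | lithium 3-lithio-1-methyl-2-oxo-1,2-dihydroquinolin-4-olate | Cn1c(=O)c([Li])c([O-])c2ccccc21.[Li+]
F5 | step 2 | 1-methyl-3-(trimethylsilyl)-4-(trimethylsilyloxy)quinolin-2(1H)-one | Cn1c(=O)c([Si](C)(C)C)c(O[Si](C)(C)C)c2ccccc21
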